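The route rests on opening the pyranone ring of the isocoumarin (C1, O2, C3, C4, C4a, C8a) at O2–C3 and C3=C4. C3=C4 is an enol-ester double bond that joins the benzylic carbon C4 to an acyl-level carbon C3 carrying the complete dienyl-oxolane side chain. One operation, acylation of an ortho-carboxylate followed by intramolecular Wittig olefination of the resulting anhydride carbonyl, should therefore form both bonds and close the ring. The precursors are a bis-silylated (2-carboxybenzyl)triphenylphosphonium bromide carrying the chlorine and both phenol oxygens, and a silyl-protected (2E,4E)-dienoyl chloride whose three stereocentres come from 2-deoxy-D-ribose. One fluoride step then unveils the target.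

Key step: step 16

Remarks on the chemistry (assumptions):
- The phthalide needed has its benzylic carbon meta to both oxygens (5,7-dimethoxy pattern). Hydroxymethylation of 3,5-dimethoxybenzoic acid would give the 4,6-isomer, so the route starts from 3,5-dimethoxybenzyl alcohol and brings in the lactone carbonyl carbon as CO2.
- The methyl ethers are kept through the acidic phosphonium-forming melt and cleaved afterwards; the silyl groups go on last.
- The acid chloride is made under neutral conditions and meets the pre-formed carboxylate with no free amine present.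

Step 1
Reactants: 1 3,5-dimethoxybenzyl alcohol
Product: 2 (2-bromo-3,5-dimethoxyphenyl)methanol
Conditions: NBS (1.0 equiv), MeCN, 0 °C → rt
Reagents that add atoms: N-bromosuccinimide, O=C1CCC(=O)N1Br
Why: Electrophilic aromatic bromination should go to C2, which is activated ortho and para by the two methoxy groups and is less crowded than C4 between them.

Step 2
Reactants: 2 (2-bromo-3,5-dimethoxyphenyl)methanol
Product: 5 5,7-dimethoxyphthalide (5,7-dimethoxy-2-benzofuran-1(3H)-one), via dilithiated aryl alkoxide 3 (not isolated), via hydroxy acid 4 (not isolated)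
Conditions: n-BuLi (2.2 equiv), THF, −78 °C; CO2, −78 °C → rt; 2 M HCl, rt
Reagents that add atoms: carbon dioxide, O=C=O
Why: Deprotonation and bromine–lithium exchange give 3, carboxylation gives 4 on acidification, and acid-catalysed lactonisation of the ortho hydroxymethyl acid closes the five-membered lactone.

Step 3
Reactants: 5 5,7-dimethoxyphthalide
Product: 6 4-chloro-5,7-dimethoxyphthalide
Conditions: SO2Cl2 (1.05 equiv), CH2Cl2, 0 °C → rt
Reagents that add atoms: sulfuryl chloride, O=S(=O)(Cl)Cl
Why: Electrophilic aromatic chlorination should go to C4, which is ortho to the C5 methoxy group, para to the C7 methoxy group and flanked only by the ring CH2, whereas C6 is wedged between two methoxy groups.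

Step 4
Reactants: 6 4-chloro-5,7-dimethoxyphthalide; 7 triphenylphosphine hydrobromide
Product: 9 (2-carboxy-6-chloro-3,5-dimethoxybenzyl)triphenylphosphonium bromide, via bromomethyl acid 8 (not isolated)
Conditions: neat melt, 175 °C, Ar; then trituration (acetone/Et2O)
Reagents that add atoms: none
Why: HBr-promoted opening of the lactone at the benzylic carbon gives 8, and triphenylphosphine then quaternises it by SN2 displacement, the standard conversion of phthalides into (2-carboxybenzyl)phosphonium salts.

Step 5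
Reactants: 9 (2-carboxy-6-chloro-3,5-dimethoxybenzyl)triphenylphosphonium bromide
Product: 10 (2-carboxy-6-chloro-3,5-dihydroxybenzyl)triphenylphosphonium bromide
Conditions: BBr3 (5 equiv), CH2Cl2, −78 °C → rt; then H2O, 0 °C
Reagents that add atoms: none
Why: Lewis acid-mediated cleavage of aryl methyl ethers (bromide attacks the methyl group of the boron-complexed ether) should leave the phosphonium group, the acid and the aryl chloride alone and keeps bromide as the only counter-ion.

Step 6
Reactants: 10 (2-carboxy-6-chloro-3,5-dihydroxybenzyl)triphenylphosphonium bromide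
Product: 12 [2-carboxy-6-chloro-3,5-bis(tert-butyldimethylsilyloxy)benzyl]triphenylphosphonium bromide, via tris-silylated salt 11 (not isolated)
Conditions: TBSCl (3.5 equiv), imidazole (7 equiv), DMF, rt; then AcOH/THF/H2O, 0 °C → rt; CH2Cl2 extraction, aq NaBr wash
Reagents that add atoms: tert-butyldimethylsilyl chloride, CC(C)(C)[Si](C)(C)Cl
Why: Imidazole-promoted silylation covers both phenols and the acid to give 11, and the silyl ester, far more labile than aryl silyl ethers, should then be hydrolysed selectively by aqueous acetic acid.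

Step 7
Reactants: 13 2-deoxy-D-ribose
Product: 14 2-deoxy-D-ribono-1,4-lactone ((4S,5R)-4-hydroxy-5-(hydroxymethyl)oxolan-2-one)
Conditions: Br2, H2O, rt
Reagents that add atoms: none
Why: Bromine-water oxidation of the aldose hemiacetal gives the aldonolactone, which settles as the five-membered lactone with both stereocentres untouched.

Step 8
Reactants: 14 2-deoxy-D-ribono-1,4-lactone
Product: 15 (4S,5R)-4-(tert-butyldimethylsilyloxy)-5-[(tert-butyldimethylsilyloxy)methyl]oxolan-2-one
Conditions: TBSCl (2.5 equiv), imidazole (5 equiv), DMF, rt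
Reagents that add atoms: tert-butyldimethylsilyl chloride, CC(C)(C)[Si](C)(C)Cl
Why: Imidazole-promoted silyl ether formation at both hydroxyl groups is routine for this lactone.

Step 9
Reactants: 15 (4S,5R)-4-(tert-butyldimethylsilyloxy)-5-[(tert-butyldimethylsilyloxy)methyl]oxolan-2-one
Product: 16 (4S,5R)-4-(tert-butyldimethylsilyloxy)-5-[(tert-butyldimethylsilyloxy)methyl]-2-methyloxolan-2-ol (both C2 epimers)
Conditions: MeLi (1.1 equiv), THF, −78 °C; AcOH (1.2 equiv), −78 °C
Reagents that add atoms: methyllithium, [Li]C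
Why: 1,2-Addition of the organolithium to the lactone carbonyl gives a lithium hemiketalate that holds at −78 °C until the acidic quench, which keeps a second addition and base-induced β-elimination in check.

Step 10
Reactants: 16 (4S,5R)-4-(tert-butyldimethylsilyloxy)-5-[(tert-butyldimethylsilyloxy)methyl]-2-methyloxolan-2-ol
Product: 18 (2R,3S,5S)-3-(tert-butyldimethylsilyloxy)-2-[(tert-butyldimethylsilyloxy)methyl]-5-methyloxolane, via oxocarbenium ion 17 (not isolated)
Conditions: Et3SiH (3 equiv), BF3·OEt2 (2 equiv, promoter), CH2Cl2, −78 → −40 °C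
Reagents that add atoms: none
Why: In this Lewis acid-promoted ionic reduction the hemiketal ionises to 17 and hydride should enter on the face cis to the ring silyloxy group and anti to the CH2OTBS arm (inside attack on the envelope with pseudoaxial silyloxy group), which puts the methyl group cis to that arm and sets C5 as S.

Step 11
Reactants: 18 (2R,3S,5S)-3-(tert-butyldimethylsilyloxy)-2-[(tert-butyldimethylsilyloxy)methyl]-5-methyloxolane
Product: 19 [(2R,3S,5S)-3-(tert-butyldimethylsilyloxy)-5-methyloxolan-2-yl]methanol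
Conditions: TFA/H2O/THF (1:1:4), 0 °C
Reagents that add atoms: none
Why: Acid-catalysed solvolysis of silyl ethers is much faster at the unhindered primary position than at the secondary one (selective desilylation).

Step 12
Reactants: 19 [(2R,3S,5S)-3-(tert-butyldimethylsilyloxy)-5-methyloxolan-2-yl]methanol
Product: 20 (2S,3S,5S)-3-(tert-butyldimethylsilyloxy)-5-methyloxolane-2-carbaldehyde
Conditions: TEMPO (0.1 equiv), PhI(OAc)2 (1.1 equiv), CH2Cl2, rt; used crude at once
Reagents that add atoms: none
Why: The oxoammonium-mediated TEMPO/PhI(OAc)2 oxidation stops at the aldehyde in anhydrous CH2Cl2 and is non-basic, so the α-alkoxy centre should not epimerise.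

Step 13
Reactants: 20 (2S,3S,5S)-3-(tert-butyldimethylsilyloxy)-5-methyloxolane-2-carbaldehyde; 21 triethyl 4-phosphonocrotonate
Product: 22 ethyl (2E,4E)-5-[(2R,3S,5S)-3-(tert-butyldimethylsilyloxy)-5-methyloxolan-2-yl]penta-2,4-dienoate
Conditions: 21 (1.3 equiv), LiN(SiMe3)2 (1.25 equiv), THF, −78 °C; then 20, −78 → 0 °C
Reagents that add atoms: none
Why: In this vinylogous Horner–Wadsworth–Emmons olefination the lithiated phosphonate reacts at its phosphorus-bearing carbon and should give the new C4=C5 bond with E geometry while C2=C3 keeps the E geometry of the reagent, and addition at −78 °C limits epimerisation of the aldehyde.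

Step 14
Reactants: 22 ethyl (2E,4E)-5-[(2R,3S,5S)-3-(tert-butyldimethylsilyloxy)-5-methyloxolan-2-yl]penta-2,4-dienoate
Product: 23 (2E,4E)-5-[(2R,3S,5S)-3-(tert-butyldimethylsilyloxy)-5-methyloxolan-2-yl]penta-2,4-dienoic acid
Conditions: LiOH (3 equiv), THF/MeOH/H2O, rt; then 1 M HCl to pH 4, 0 °C
Reagents that add atoms: lithium hydroxide, [Li+].[OH-]
Why: Ester saponification with hydroxide should be tolerated by the secondary silyl ether and the diene, and brief acidification to pH 4 liberates the acid.

Step 15
Reactants: 23 (2E,4E)-5-[(2R,3S,5S)-3-(tert-butyldimethylsilyloxy)-5-methyloxolan-2-yl]penta-2,4-dienoic acid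
Product: 24 (2E,4E)-5-[(2R,3S,5S)-3-(tert-butyldimethylsilyloxy)-5-methyloxolan-2-yl]penta-2,4-dienoyl chloride
Conditions: 1-chloro-N,N,2-trimethylprop-1-en-1-amine (1.0 equiv), CH2Cl2, 0 °C → rt; solution used directly
Reagents that add atoms: 1-chloro-N,N,2-trimethylprop-1-en-1-amine, CC(C)=C(Cl)N(C)C
Why: The α-chloroenamine converts the acid into the acid chloride under neutral conditions (an amide is formed instead of HCl), which protects the silyl ether and the acid-sensitive dienylic C–O bond.

Step 16
Reactants: 24 (2E,4E)-5-[(2R,3S,5S)-3-(tert-butyldimethylsilyloxy)-5-methyloxolan-2-yl]penta-2,4-dienoyl chloride; 12 [2-carboxy-6-chloro-3,5-bis(tert-butyldimethylsilyloxy)benzyl]triphenylphosphonium bromide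
Product: 28 6,8-bis(tert-butyldimethylsilyloxy)-5-chloro-3-[(1E,3E)-4-[(2R,3S,5S)-3-(tert-butyldimethylsilyloxy)-5-methyloxolan-2-yl]buta-1,3-dien-1-yl]-1H-isochromen-1-one, via mixed anhydride phosphonium salt 25 (not isolated), via benzylic ylide 26 (not isolated), via oxaphosphetane 27 (not isolated)
Conditions: 12, Et3N (1.0 equiv), CH2Cl2, 0 °C; 24 (1.05 equiv), 0 °C; then Et3N (1.5 equiv), 0 → 40 °C
Reagents that add atoms: none
Why: The first equivalent of Et3N turns 12 into its carboxylate, which is acylated by 24 to mixed anhydride 25 (O2–C3 formed); the second portion deprotonates the benzylic CH2, acidified by the phosphonium group and the ortho aroyl group, to ylide 26, whose carbon adds to the dienoyl-derived carbonyl to give oxaphosphetane 27, and cycloreversion expels Ph3PO and leaves C3=C4. The closest known reaction type is the synthesis of 3-substituted isocoumarins from (2-carboxybenzyl)triphenylphosphonium salts, acid chlorides and Et3N, an intramolecular Wittig olefination of an anhydride carbonyl. The pyranone ring is closed by 6-exo-trig attack of C4 on the C3 carbonyl, the carbonyl oxygen lying outside the new ring before it leaves with phosphorus. No stereocentre is created, and the (2E,4E) geometry and the three oxolane centres enter finished and meet only Et3N and mild heat. Chemoselectivity (O-acylation before any ylide exists, and no free amine beside the acid chloride, which also shuts off ketene formation) is secured by the order of addition. Regioselectivity between the two anhydride carbonyls is secured by ring size, since attack on the aroyl carbonyl would need a four-membered ring and conjugate addition to the diene an eight- or ten-membered one.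

Step 17
Reactants: 28 6,8-bis(tert-butyldimethylsilyloxy)-5-chloro-3-[(1E,3E)-4-[(2R,3S,5S)-3-(tert-butyldimethylsilyloxy)-5-methyloxolan-2-yl]buta-1,3-dien-1-yl]-1H-isochromen-1-one
Product: 29 5-chloro-6,8-dihydroxy-3-[(1E,3E)-4-[(2R,3S,5S)-3-hydroxy-5-methyloxolan-2-yl]buta-1,3-dien-1-yl]-1H-isochromen-1-one (CNP0086741.1)
Conditions: HF·pyridine (excess), pyridine, THF, 0 °C → rt
Reagents that add atoms: none
Why: Fluoride-induced cleavage of the two aryl and one alkyl silyl ethers (global desilylation) in a pyridine-buffered, slightly acidic medium should leave the lactone, diene, aryl chloride and the three stereocentres alone.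

Compound list
1 | 3,5-dimethoxybenzyl alcohol | COc1cc(CO)cc(OC)c1 | starting material
2 | (2-bromo-3,5-dimethoxyphenyl)methanol | COc1cc(CO)c(Br)c(OC)c1 | intermediate
3 | lithium (2-lithio-3,5-dimethoxyphenyl)methanolate (not isolated) | [Li]OCc1cc(OC)cc(OC)c1[Li] | intermediate
4 | 2-(hydroxymethyl)-4,6-dimethoxybenzoic acid (not isolated) | OCc1cc(OC)cc(OC)c1C(=O)O | intermediate
5 | 5,7-dimethoxyphthalide | COc1cc(OC)c2C(=O)OCc2c1 | intermediate
6 | 4-chloro-5,7-dimethoxyphthalide | COc1cc(OC)c2C(=O)OCc2c1Cl | intermediate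
7 | triphenylphosphine hydrobromide | [Br-].[PH+](c1ccccc1)(c1ccccc1)c1ccccc1 | starting material
8 | 2-(bromomethyl)-3-chloro-4,6-dimethoxybenzoic acid (not isolated) | COc1cc(OC)c(C(=O)O)c(CBr)c1Cl | intermediate
9 | (2-carboxy-6-chloro-3,5-dimethoxybenzyl)triphenylphosphonium bromide | COc1cc(OC)c(C(=O)O)c(C[P+](c2ccccc2)(c2ccccc2)c2ccccc2)c1Cl.[Br-] | intermediate
10 | (2-carboxy-6-chloro-3,5-dihydroxybenzyl)triphenylphosphonium bromide | Oc1cc(O)c(C(=O)O)c(C[P+](c2ccccc2)(c2ccccc2)c2ccccc2)c1Cl.[Br-] | intermediate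
11 | {2-[(tert-butyldimethylsilyloxy)carbonyl]-6-chloro-3,5-bis(tert-butyldimethylsilyloxy)benzyl}triphenylphosphonium bromide (not isolated) | CC(C)(C)[Si](C)(C)OC(=O)c1c(O[Si](C)(C)C(C)(C)C)cc(O[Si](C)(C)C(C)(C)C)c(Cl)c1C[P+](c1ccccc1)(c1ccccc1)c1ccccc1.[Br-] | intermediate
12 | [2-carboxy-6-chloro-3,5-bis(tert-butyldimethylsilyloxy)benzyl]triphenylphosphonium bromide | OC(=O)c1c(O[Si](C)(C)C(C)(C)C)cc(O[Si](C)(C)C(C)(C)C)c(Cl)c1C[P+](c1ccccc1)(c1ccccc1)c1ccccc1.[Br-] | intermediate
13 | 2-deoxy-D-ribose | O=CC[C@H](O)[C@H](O)CO | starting material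
14 | 2-deoxy-D-ribono-1,4-lactone, (4S,5R) | O=C1C[C@H](O)[C@@H](CO)O1 | intermediate
15 | (4S,5R)-4-(tert-butyldimethylsilyloxy)-5-[(tert-butyldimethylsilyloxy)methyl]oxolan-2-one | O=C1C[C@H](O[Si](C)(C)C(C)(C)C)[C@@H](CO[Si](C)(C)C(C)(C)C)O1 | intermediate
16 | (4S,5R)-4-(tert-butyldimethylsilyloxy)-5-[(tert-butyldimethylsilyloxy)methyl]-2-methyloxolan-2-ol, both C2 epimers | CC1(O)C[C@H](O[Si](C)(C)C(C)(C)C)[C@@H](CO[Si](C)(C)C(C)(C)C)O1 | intermediate
17 | cyclic oxocarbenium ion of 16 after loss of hydroxide, (4S,5R) (not isolated) | CC=1C[C@H](O[Si](C)(C)C(C)(C)C)[C@@H](CO[Si](C)(C)C(C)(C)C)[O+]=1 | intermediate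
18 | (2R,3S,5S)-3-(tert-butyldimethylsilyloxy)-2-[(tert-butyldimethylsilyloxy)methyl]-5-methyloxolane | C[C@H]1C[C@H](O[Si](C)(C)C(C)(C)C)[C@@H](CO[Si](C)(C)C(C)(C)C)O1 | intermediate
19 | [(2R,3S,5S)-3-(tert-butyldimethylsilyloxy)-5-methyloxolan-2-yl]methanol | C[C@H]1C[C@H](O[Si](C)(C)C(C)(C)C)[C@@H](CO)O1 | intermediate
20 | (2S,3S,5S)-3-(tert-butyldimethylsilyloxy)-5-methyloxolane-2-carbaldehyde | C[C@H]1C[C@H](O[Si](C)(C)C(C)(C)C)[C@@H](C=O)O1 | intermediate
21 | triethyl 4-phosphonocrotonate | CCOC(=O)/C=C/CP(=O)(OCC)OCC | starting material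
22 | ethyl (2E,4E)-5-[(2R,3S,5S)-3-(tert-butyldimethylsilyloxy)-5-methyloxolan-2-yl]penta-2,4-dienoate | C[C@H]1C[C@H](O[Si](C)(C)C(C)(C)C)[C@@H](/C=C/C=C/C(=O)OCC)O1 | intermediate
23 | (2E,4E)-5-[(2R,3S,5S)-3-(tert-butyldimethylsilyloxy)-5-methyloxolan-2-yl]penta-2,4-dienoic acid | C[C@H]1C[C@H](O[Si](C)(C)C(C)(C)C)[C@@H](/C=C/C=C/C(=O)O)O1 | intermediate
24 | (2E,4E)-5-[(2R,3S,5S)-3-(tert-butyldimethylsilyloxy)-5-methyloxolan-2-yl]penta-2,4-dienoyl chloride | C[C@H]1C[C@H](O[Si](C)(C)C(C)(C)C)[C@@H](/C=C/C=C/C(Cl)=O)O1 | intermediate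
25 | mixed anhydride of 23 and the benzoic acid of 12, phosphonium bromide (not isolated) | C[C@H]1C[C@H](O[Si](C)(C)C(C)(C)C)[C@@H](/C=C/C=C/C(=O)OC(=O)c2c(O[Si](C)(C)C(C)(C)C)cc(O[Si](C)(C)C(C)(C)C)c(Cl)c2C[P+](c2ccccc2)(c2ccccc2)c2ccccc2)O1.[Br-] | intermediate
26 | benzylic triphenylphosphonium ylide of 25 (not isolated) | C[C@H]1C[C@H](O[Si](C)(C)C(C)(C)C)[C@@H](/C=C/C=C/C(=O)OC(=O)c2c(O[Si](C)(C)C(C)(C)C)cc(O[Si](C)(C)C(C)(C)C)c(Cl)c2C=P(c2ccccc2)(c2ccccc2)c2ccccc2)O1 | intermediate
27 | oxaphosphetane spanning C3 and C4 of the closed lactone ring (not isolated) | C[C@H]1C[C@H](O[Si](C)(C)C(C)(C)C)[C@@H](/C=C/C=C/C23OC(=O)c4c(O[Si](C)(C)C(C)(C)C)cc(O[Si](C)(C)C(C)(C)C)c(Cl)c4C2P(c2ccccc2)(c2ccccc2)(c2ccccc2)O3)O1 | intermediate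
28 | 6,8-bis(tert-butyldimethylsilyloxy)-5-chloro-3-[(1E,3E)-4-[(2R,3S,5S)-3-(tert-butyldimethylsilyloxy)-5-methyloxolan-2-yl]buta-1,3-dien-1-yl]-1H-isochromen-1-one | C[C@H]1C[C@H](O[Si](C)(C)C(C)(C)C)[C@@H](/C=C/C=C/c2cc3c(Cl)c(O[Si](C)(C)C(C)(C)C)cc(O[Si](C)(C)C(C)(C)C)c3c(=O)o2)O1 | intermediate
29 | 5-chloro-6,8-dihydroxy-3-[(1E,3E)-4-[(2R,3S,5S)-3-hydroxy-5-methyloxolan-2-yl]buta-1,3-dien-1-yl]-1H-isochromen-1-one | C[C@H]1C[C@H](O)[C@@H](/C=C/C=C/c2cc3c(Cl)c(O)cc(O)c3c(=O)o2)O1 | target

Total step count: 17.
Longest linear sequence: 11 steps (steps 7–17, from 13). The aromatic branch is 8 steps from 1 (steps 1–6, then 16 and 17).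

Steps most likely to fail

1. Step 16. The extended dienoyl electrophile may be consumed by side reactions before ring closure keeps pace: scrambling of the mixed anhydride, ε-deprotonation to a ketene, conjugate addition, or erosion of the diene geometry or of the oxolane α-centre. The fallback closes the ring first with a two-carbon acyl partner and makes the central C–C bond of the diene afterwards by Stille coupling. It sets out from 20 and 12 and comes back at 28. Takai iodo-olefination of 20 (CrCl2, CHI3, THF, 0 °C) should give the (E)-vinyl iodide F1. Saponification (LiOH, aq THF) of commercial ethyl (2E)-3-(tributylstannyl)prop-2-enoate gives the stannyl acrylic acid F2, and the chloroenamine of step 15 converts it into the acid chloride F3. The same carboxylate acylation and Wittig closure of 12 with F3 should give the 3-(2-stannylethenyl)isocoumarin F4. Coupling of F1 with F4 (PdCl2(MeCN)2, DMF, rt) joins the two alkenes with retention of both geometries and returns to 28.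

2. Step 4. Lactone opening at the hindered benzylic carbon may stay incomplete, or the electron-rich acid may lose CO2 and part of its ether groups at melt temperature. The fallback opens the lactone with base and traps the open form as an ester. It sets out from 6 and comes back at 9. NaOH (1 equiv, aq MeOH, evaporation) followed by allyl bromide in DMF should give the allyl hydroxymethyl benzoate F5. An Appel reaction (CBr4, PPh3, CH2Cl2, 0 °C) gives the benzylic bromide F6, and PPh3 in toluene at 80 °C gives the allyl ester phosphonium bromide F7. Allyl transfer to morpholine with catalytic Pd(PPh3)4 in CH2Cl2, followed by a wash with dilute aqueous HBr, returns 9.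

3. Step 13. The basic phosphonate anion may epimerise the α-alkoxy aldehyde or eliminate the β-silyloxy group, and the new double bond may form with incomplete E selectivity. The fallback uses two successive two-carbon Wittig homologations with non-basic stabilised ylides. It sets out from 20 and comes back at 22. (Triphenylphosphoranylidene)acetaldehyde in toluene at 60–80 °C should give the (E)-enal F8, and ethyl (triphenylphosphoranylidene)acetate in CH2Cl2 at rt then gives 22.

Further compounds
F1 | step 16 | tert-butyl{[(2R,3S,5S)-2-[(E)-2-iodoethenyl]-5-methyloxolan-3-yl]oxy}dimethylsilane | C[C@H]1C[C@H](O[Si](C)(C)C(C)(C)C)[C@@H](/C=C/I)O1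
F2 | step 16 | (2E)-3-(tributylstannyl)prop-2-enoic acid | CCCC[Sn](CCCC)(CCCC)/C=C/C(=O)O
F3 | step 16 | (2E)-3-(tributylstannyl)prop-2-enoyl chloride | CCCC[Sn](CCCC)(CCCC)/C=C/C(Cl)=O
F4 | step 16 | 6,8-bis(tert-butyldimethylsilyloxy)-5-chloro-3-[(E)-2-(tributylstannyl)ethenyl]-1H-isochromen-1-one | CCCC[Sn](CCCC)(CCCC)/C=C/c1cc2c(Cl)c(O[Si](C)(C)C(C)(C)C)cc(O[Si](C)(C)C(C)(C)C)c2c(=O)o1
F5 | step 4 | prop-2-en-1-yl 3-chloro-2-(hydroxymethyl)-4,6-dimethoxybenzoate | C=CCOC(=O)c1c(OC)cc(OC)c(Cl)c1CO
F6 | step 4 | prop-2-en-1-yl 2-(bromomethyl)-3-chloro-4,6-dimethoxybenzoate | C=CCOC(=O)c1c(OC)cc(OC)c(Cl)c1CBr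
F7 | step 4 | {6-chloro-3,5-dimethoxy-2-[(prop-2-en-1-yloxy)carbonyl]benzyl}triphenylphosphonium bromide | C=CCOC(=O)c1c(OC)cc(OC)c(Cl)c1C[P+](c1ccccc1)(c1ccccc1)c1ccccc1.[Br-]
F8 | step 13 | (2E)-3-[(2R,3S,5S)-3-(tert-butyldimethylsilyloxy)-5-methyloxolan-2-yl]prop-2-enal | C[C@H]1C[C@H](O[Si](C)(C)C(C)(C)C)[C@@H](/C=C/C=O)O1
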